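**Atom numbers used throughout (iridal numbering):** C1 = CHO; C2 = olefinic carbon bearing CH3; C3 = CH2OH; C4, C5 = chain CH2; C6 = ring CH; C7 = ring olefinic carbon; C8, C9 = ring CH2; C10 = C(OH)CH3; C11 = quaternary ring carbon; C12, C13 = CH2; C14=C15 = side-chain olefin; C16 (CH–O), C17, C18 (CHOH), C19 (C–O) = oxolane carbons; C20–C23 = 4-methylpent-3-enyl tail. The target is (2Z,6R,10S,11S,14E,16R,18R,19S).

## The problem

The target is a monocyclic C30 triterpenoid. Its cyclohexane (C6–C11) carries on three contiguous carbons a CH stereocentre (C6, hydroxypropyl arm), an all-carbon quaternary centre (C11) and a tertiary carbinol (C10). C7 bears an exocyclic, tetrasubstituted (Z)-α-methyl enal. This olefin is the hardest element: the two ring neighbours of C7 (C6 and C8) differ only beyond the α-carbon, so carbonyl olefination at C7 has no basis for selectivity and neither isomer is clearly favoured at equilibrium. C11 carries two sterically similar groups (CH3, CH2R), so it is a weak control element for C6 and C10 unless one group is temporarily made very different. The oxolane (C16, C18, C19) is four carbons and an (E)-trisubstituted olefin away from the ring, so it needs its own source of absolute configuration and a geometry-secure union. The enal (E/Z drift via dienolate, 1,2-addition), the C1-aldehyde/C3-alcohol differentiation, the tertiary alcohol and the acid-sensitive trisubstituted olefins limit the endgame.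

The enabling feature is that C1 and C6 are cis on C2=C7, so C1 and C4 are 1,6-related along C1–C2=C7–C6–C5–C4. A C1–C4 bond would close a cyclohexene ("ring A′") that contains the tetrasubstituted olefin and places O–C1 and the C3 oxygen in an aldol relationship across that bond. The target is therefore the retro-aldol product of a Diels–Alder adduct of a 1-oxy-diene (C1=C2–C7=C6) and an acrylate (C5=C4–C3). In addition, ring C6–C11 maps onto an o-anisic acid (C10 = C–OMe, C11 = ipso carbon, C12 = carboxyl carbon).

## Retrosynthesis

**C1 oxidation level.** Target 40 is traced to tetraol 39. The enal is unveiled last by chemoselective allylic oxidation, so the isomerisable aldehyde is never exposed to bases, hydrides or boranes. Tetraol 39 comes from the tris-silyl ether 38.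

**C13–C14.** The bond between sp3 C13 and sp2 C14 is cut (B-alkyl Suzuki coupling) to give the C11-vinyl core 22 and the (E)-iodoalkene 36. Cutting C14=C15 by olefination instead would give a trisubstituted olefin without E control. The (E)-geometry is better made by alkyne carbometalation on the small fragment. The two halves are of similar size and carry all stereocentres.

**C12=C13 and the silyl groups.** Vinyl compound 22 comes from aldehyde 21, and this from amide 20, the silylated form of triol 19. C12 is thus a former carboxamide carbon, which ties the quaternary centre to an aromatic acid.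

**C1–C4 reconnection (retro-aldol transform).** Triol 19 comes from enal ester 18. Joining C1 to C4 in 18 gives the bicyclic β-silyloxy ester 16. This removes the geometric problem, because in 16 the C2=C7 bond is endocyclic in ring A′. The forward step must only cleave an allylic C–C bond of an alkoxide (17).

**C10–CH3.** Alcohol 16 comes from ketone 15 by methyl addition, and 15 from enol ether 14. This is done on the rigid bicycle, where C11–CH3 is axial and the attack trajectory is defined.

**Ring A′ (key disconnection).** The C5–C6 and C1–C4 bonds of 14 are cut (Diels–Alder) to give silyl dienol ether 12 and methyl acrylate 13. This one step creates C6, both ring A′ bonds and the olefin lock. Diene 12 is planar at ring B, so the amide on C11 can control the face.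

**Dearomatisation.** Diene 12 comes from aldehyde 11 and alcohol 10. The C11–CH3 bond and the two ring sp3 centres of 10 are removed (Birch reductive alkylation) to give anisamide 8. The methoxy group fixes the later C10 carbonyl, the chiral amide sets C11, and the alkyl arm fixes C7=C6. Arene 8 comes from 6 and 4, made from acid 1, auxiliary 2 and boronate 5.

**Oxolane fragment.** Iodide 36 comes from alkyne 34, aldehyde 33, diol 32 and benzyl ether 31. The ring O–C16 bond of 31 is cut (inverting 5-exo displacement) to give mesylate 29. This comes from the 1,3-syn epoxy alcohol 28 and homoallylic alcohol 27, assembled from enyne 24 and glycidyl ether 25. Enyne 24 comes from bromide 23.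

## Roads not taken

Alternative 1: (the most obvious) Cut C2=C7. The ring is built by conjugate addition/enolate alkylation on a 4-oxygenated 2-methylcyclohexenone to give ketone A1. C7 is then olefinated with a 2-phosphonopropionate to give enoate A2. C6 and C8 differ only at the β-position, so olefination of this hindered, epimerisable ketone has no source of Z-selectivity and is slow for a tetrasubstituted product. The chosen plan fixes the geometry by a ring instead of hoping for selectivity.

Alternative 2: Cut C2–C3, the biogenetic "seco-A" bond. Robinson annulation gives octalone A3. Deconjugative alkylation at C2, reduction and activation at C7 would set up a Grob fragmentation to C7=C2 and a C3 aldehyde. A concerted, stereospecific fragmentation needs a nucleofuge on the fully substituted ring-fusion carbon C7, antiperiplanar to C2–C3, and one configuration at a new quaternary C2. That means six stereocentres, three made only to be destroyed, and a tertiary sulfonate that would ionise and rearrange. The chosen plan fragments a secondary alkoxide and needs no extra quaternary centre.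

Alternative 3: Form C5–C6 and lock the olefin in a seven-membered ring by joining C1 to C3. Rhodium-vinylcarbenoid cyclopropanation of a 2-(cyclohexenyl)propene and divinylcyclopropane rearrangement (formal [4+3]) would give cycloheptadiene ester A4 with C6 and the Z olefin set. The carbenoid carbon brings an ester that is one carbon too many. The C1–C3 bond has no aldol relationship and must be excised oxidatively, and C3=C4 must be reduced, which costs at least six redox steps after the key step. The six-membered lock of the chosen plan opens in one retro-aldol step, and its arene precursor also solves the C10/C11 regiochemistry.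

Key step: step 7

## Assumptions

Assumption 1: with the (R)-auxiliary 2, methylation of enolate 9 is taken to occur on the face that gives the C11 configuration drawn (chelated amide-enolate model); if the sense is the opposite, the enantiomer of 2 is used and nothing else changes.

Assumption 2: the vanadium-directed epoxidation of 27 is taken to give the 1,3-syn epoxy alcohol (carbinol substituent equatorial in the chair-like vanadate); the fallback covers the other outcome.

## Route

Step 1
Reactants: 1 5-bromo-2-methoxybenzoic acid; 2 (R)-2-(methoxymethyl)pyrrolidine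
Product: 4 (R)-(5-bromo-2-methoxyphenyl)[2-(methoxymethyl)pyrrolidin-1-yl]methanone, via acid chloride 3 (not isolated)
Conditions: (COCl)2, cat. DMF, CH2Cl2, 0 °C → rt; then 2, Et3N, CH2Cl2, 0 °C
Reagents that add atoms: none
Why: Acid chloride formation and N-acylation of the secondary amine; no stereocentre is touched.

Step 2
Reactants: 4 aryl bromide; 5 isopropenylboronic acid pinacol ester
Product: 6 (R)-[2-methoxy-5-(prop-1-en-2-yl)phenyl][2-(methoxymethyl)pyrrolidin-1-yl]methanone
Conditions: Pd(dppf)Cl2 (cat.), K2CO3, dioxane/H2O, 85 °C
Reagents that add atoms: none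
Why: Suzuki–Miyaura coupling of an aryl bromide with an alkenyl boronate; amide and aryl ether are inert.

Step 3
Reactants: 6 isopropenyl arene
Product: 8 (R)-[5-(1-hydroxypropan-2-yl)-2-methoxyphenyl][2-(methoxymethyl)pyrrolidin-1-yl]methanone (both epimers at C2), via alkylborane 7 (not isolated)
Conditions: 9-BBN, THF, 0 °C → rt; then NaOH, H2O2, 0 °C
Reagents that add atoms: hydrogen peroxide, SMILES OO
Why: Anti-Markovnikov hydroboration–oxidation of the 1,1-disubstituted styrene; 9-BBN does not reduce the tertiary amide. The new benzylic centre (C2) forms as both epimers, which is immaterial because C2 becomes sp2 in step 6.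

Step 4
Reactants: 8 anisamide alcohol
Product: 10 1,4-cyclohexadiene with C11 quaternary (CH3 and auxiliary carboxamide), C10=C9 methyl enol ether and C7=C6 olefin bearing the 1-hydroxypropan-2-yl arm, via dipotassium enolate 9 (not isolated)
Conditions: K (2.2 equiv), NH3/THF, −78 °C (no added alcohol); piperylene; MeI (1.1 equiv), −78 °C; aq. NH4Cl
Reagents that add atoms: iodomethane, SMILES CI
Why: Birch reductive alkylation of a chiral o-anisamide: two-electron reduction with protonation at C8 by the substrate's own hydroxyl gives amide enolate 9, whose C-methylation under auxiliary control creates C11. The methoxy group fixes the enol ether as C10=C9 and the alkyl arm keeps C7=C6. The potassium alkoxide is not expected to be methylated by one equivalent of MeI at −78 °C.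

Step 5
Reactants: 10 dienyl alcohol
Product: 11 the corresponding aldehyde (C1 = CHO; both epimers at C2)
Conditions: SO3·pyridine, DMSO, i-Pr2NEt, CH2Cl2, 0 °C
Reagents that add atoms: none
Why: Parikh–Doering oxidation is non-acidic, so the methyl enol ether and the skipped diene should survive; the α-branched aldehyde is used crude to avoid conjugation.

Step 6
Reactants: 11 aldehyde
Product: 12 (1E)-tert-butyldimethylsilyl dienol ether (diene C1=C2–C7=C6)
Conditions: TBSOTf, Et3N, CH2Cl2, −78 → 0 °C
Reagents that add atoms: tert-butyldimethylsilyl triflate, SMILES CC(C)(C)[Si](C)(C)OS(=O)(=O)C(F)(F)F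
Why: Soft enolisation and O-silylation removes the doubly activated C2–H. The (E)-enol ether (OSi cis to CH3, trans to the bulkier ring) should predominate and is the isomer that can reach the s-cis conformation.

Step 7
Reactants: 12 silyl dienol ether; 13 methyl acrylate
Product: 14 Diels–Alder adduct: ring A′ (C1–C2=C7–C6–C5–C4) fused to ring B, C1–OTBS and C4–CO2Me (diastereomer mixture at C1/C4), C6–H trans to C11–CH3
Conditions: 13 (10 equiv), BHT (cat.), toluene, 110 °C, sealed tube
Reagents that add atoms: none
Why: Concerted, asynchronous normal-demand Diels–Alder cycloaddition, the closest known type being that of 1-silyloxy semicyclic dienes with acrylic esters. Ring A′ is closed by [4+2] closure, the acrylate β-carbon C5 bonding to C6 and the α-carbon C4 to C1. The required "ortho" regioselectivity is secured by the C1 silyloxy group, which puts the largest HOMO coefficient on C6. The new stereocentre C6 is controlled by C11: ring B is a nearly planar 1,4-cyclohexadiene whose faces at C6 are flanked by CH3 and by the bulky pyrrolidine carboxamide, so the dienophile should add anti to the amide and place C5 cis to C11–CH3. The stereocentres C1 and C4 form as an endo/exo mixture that does not matter, since both are destroyed in step 10. Because C1 and C6 are both members of the new ring, C1 is necessarily cis to C6 on C2=C7, which fixes the (2Z) geometry of the later enal. The (1E)-enol ether and the ring-enforced outward position of C11 on C6 allow the s-cis conformation, and the isolated C10=C9 enol ether cannot act as a diene.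

Step 8
Reactants: 14 Diels–Alder adduct
Product: 15 C10 ketone (β-keto amide)
Conditions: oxalic acid (aq.), THF, 0 °C → rt
Reagents that add atoms: water, SMILES O
Why: Mild hydrolysis of the methyl enol ether (protonation at C9, water capture at C10); the secondary TBS ether and the ester should be stable to oxalic acid.

Step 9
Reactants: 15 ketone
Product: 16 C10 tertiary alcohol (C10–OH cis to C11–CH3 and to C6–C5)
Conditions: MeLi, CeCl3, THF, −78 °C
Reagents that add atoms: methyllithium, SMILES [Li]C
Why: Organocerium 1,2-addition is non-basic and ketone-selective over the ester. In the rigid bicycle C11–CH3 is axial and the amide equatorial, so the nucleophile should add axially to C10 anti to C11–CH3, which gives the target's C10 configuration.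

Step 10
Reactants: 16 bicyclic β-silyloxy ester
Product: 18 monocyclic (2Z)-enal methyl ester, via C1 alkoxide 17 (not isolated)
Conditions: TBAF, THF, 0 °C → rt
Reagents that add atoms: none
Why: Fluoride removes the C1 silyl group and alkoxide 17 undergoes retro-aldol cleavage of the allylic C1–C4 bond, driven by formation of the conjugated enal and irreversible protonation of the ester enolate. Because C1 and C6 were ring members, only the (Z)-enal can form.

Step 11
Reactants: 18 enal ester
Product: 19 triol (C1–OH allylic, C3–OH, C10–OH)
Conditions: DIBAL-H, CH2Cl2, −78 → 0 °C; Rochelle salt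
Reagents that add atoms: none
Why: DIBAL-H reduces the enal (1,2) and the methyl ester to primary alcohols; the hindered tertiary amide should survive at low temperature. The olefin geometry is now stored as an allylic alcohol.

Step 12
Reactants: 19 triol
Product: 20 tris(triethylsilyl) ether
Conditions: TESOTf (3.5 equiv), 2,6-lutidine, CH2Cl2, −78 → 0 °C
Reagents that add atoms: triethylsilyl triflate, SMILES CC[Si](CC)(CC)OS(=O)(=O)C(F)(F)F
Why: The silyl triflate silylates both primary and the tertiary hydroxyl, so the later β-oxy aldehyde cannot undergo retro-aldol cleavage and hydride reagents are not consumed.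

Step 13
Reactants: 20 silylated amide
Product: 21 C12 aldehyde
Conditions: Cp2Zr(H)Cl, THF, rt
Reagents that add atoms: none
Why: Schwartz's reagent reduces tertiary amides to aldehydes through a zirconated hemiaminal and releases the auxiliary; silyl ethers and the tetrasubstituted olefin are inert.

Step 14
Reactants: 21 aldehyde
Product: 22 C11-vinyl core (C12=C13)
Conditions: Ph3PCH3Br, KHMDS, THF, 0 °C → rt
Reagents that add atoms: methyltriphenylphosphonium bromide, SMILES C[P+](c1ccccc1)(c1ccccc1)c1ccccc1.[Br-]
Why: Wittig methylenation of a non-enolisable neopentyl aldehyde.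

Step 15
Reactants: 23 5-bromo-2-methylpent-2-ene
Product: 24 6-methylhept-5-en-1-yne
Conditions: LiC≡CH·H2NCH2CH2NH2, DMSO, 10 °C → rt
Reagents that add atoms: lithium acetylide–ethylenediamine complex, SMILES [Li+].[C-]#C.NCCN
Why: SN2 alkylation of acetylide by a primary bromide.

Step 16
Reactants: 24 enyne; 25 (S)-benzyl glycidyl ether
Product: 27 (2S,4E)-1-(benzyloxy)-5,9-dimethyldeca-4,8-dien-2-ol, via alkenylalane 26 (not isolated)
Conditions: Me3Al, Cp2ZrCl2 (cat.), CH2Cl2, rt; n-BuLi, hexane/THF, −30 °C; 25, −30 °C → rt
Reagents that add atoms: trimethylaluminium, SMILES C[Al](C)C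
Why: Zirconium-catalysed syn-carboalumination (Negishi) places CH3 on C19 and Al on C18 with (E) geometry. The derived alanate opens the epoxide at the terminal carbon C17, keeping the olefin geometry and the C16 configuration of 25.

Step 17
Reactants: 27 homoallylic alcohol
Product: 28 1,3-syn 3,4-epoxy alcohol (epoxide C18–C19)
Conditions: VO(acac)2 (cat.), t-BuOOH, CH2Cl2, 0 °C → rt
Reagents that add atoms: tert-butyl hydroperoxide, SMILES CC(C)(C)OO
Why: Hydroxyl-directed vanadium-catalysed epoxidation reaches only the homoallylic C18=C19 olefin, not C22=C23. A chair-like vanadate with the C15 substituent equatorial and allylic-strain control from the cis C19–CH3 should favour the 1,3-syn isomer.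

Step 18
Reactants: 28 epoxy alcohol
Product: 29 epoxy mesylate
Conditions: MsCl, Et3N, CH2Cl2, 0 °C
Reagents that add atoms: methanesulfonyl chloride, SMILES CS(=O)(=O)Cl
Why: Mesylation turns O16 into the leaving group and stops it from opening the epoxide.

Step 19
Reactants: 29 epoxy mesylate
Product: 31 oxolane benzyl ether (C16, C18, C19 as in the target), via diol mesylate 30 (not isolated)
Conditions: HClO4 (cat.), THF/H2O, 0 °C; then K2CO3, MeOH, 40 °C
Reagents that add atoms: water, SMILES O
Why: Acid-catalysed hydrolysis opens the trisubstituted epoxide at the tertiary C19 with inversion, C18–O being retained. The C19 hydroxyl then displaces the C16 mesylate (5-exo-tet, inversion), which places the C16 substituent cis to C18–OH and C19–CH3.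

Step 20
Reactants: 31 benzyl ether
Product: 32 oxolane diol (C15–OH, C18–OH)
Conditions: lithium naphthalenide, THF, −25 °C
Reagents that add atoms: none
Why: Radical-anion debenzylation, which unlike hydrogenolysis spares the trisubstituted olefin.

Step 21
Reactants: 32 diol
Product: 33 C15 aldehyde (may exist as its bicyclic lactol)
Conditions: TEMPO (cat.), PhI(OAc)2, CH2Cl2, rt
Reagents that add atoms: none
Why: Oxoammonium oxidation is selective for the primary alcohol over the secondary C18–OH.

Step 22
Reactants: 33 aldehyde
Product: 34 5-ethynyl oxolan-3-ol (C15≡C14)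
Conditions: dimethyl (1-diazo-2-oxopropyl)phosphonate, K2CO3, MeOH, 0 °C → rt
Reagents that add atoms: dimethyl (1-diazo-2-oxopropyl)phosphonate, SMILES COP(=O)(OC)C(=[N+]=[N-])C(C)=O
Why: Ohira–Bestmann homologation of the α-alkoxy aldehyde (or its lactol) under mild carbonate conditions.

Step 23
Reactants: 34 alkyne
Product: 36 (E)-iodoalkene (I on C14, CH3 on C15), via alkenylalane 35 (not isolated)
Conditions: Me3Al, Cp2ZrCl2, CH2Cl2, 0 °C → rt; I2, THF, −30 °C
Reagents that add atoms: trimethylaluminium, SMILES C[Al](C)C; iodine, SMILES II
Why: A second syn-carboalumination puts CH3 on C15 and Al on C14; iodinolysis with retention gives the (E)-iodoalkene. The free hydroxyl is carried as its aluminium alkoxide.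

Step 24
Reactants: 22 C11-vinyl core; 36 (E)-iodoalkene
Product: 38 coupled tris(triethylsilyl) ether with the complete carbon skeleton, via alkylborane 37 (not isolated)
Conditions: 22, 9-BBN, THF, rt → 40 °C; then 36, Pd(dppf)Cl2, AsPh3, Cs2CO3, DMF/H2O, rt
Reagents that add atoms: none
Why: 9-BBN hydroborates only the monosubstituted vinyl group of 22. B-alkyl Suzuki–Miyaura coupling forms C13–C14 with retention of the (E) geometry.

Step 25
Reactants: 38 tris-silyl ether
Product: 39 tetraol (C1–OH, C3–OH, C10–OH, C18–OH)
Conditions: HF·pyridine, pyridine, THF, 0 °C → rt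
Reagents that add atoms: none
Why: Buffered fluoride cleaves the three triethylsilyl ethers and nothing else.

Step 26
Reactants: 39 tetraol
Product: 40 CNP0155390.1
Conditions: MnO2, CH2Cl2, rt
Reagents that add atoms: none
Why: MnO2 oxidises only the allylic primary alcohol (C1), leaving the saturated primary (C3), secondary (C18) and tertiary (C10) alcohols; the tetrasubstituted olefin geometry is not affected.

## Compound list

1 | 5-bromo-2-methoxybenzoic acid | COc1ccc(Br)cc1C(=O)O | starting material
2 | (R)-2-(methoxymethyl)pyrrolidine | COC[C@H]1CCCN1 | starting material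
3 | 5-bromo-2-methoxybenzoyl chloride | COc1ccc(Br)cc1C(Cl)=O | intermediate (not isolated)
4 | (R)-(5-bromo-2-methoxyphenyl)[2-(methoxymethyl)pyrrolidin-1-yl]methanone | COC[C@H]1CCCN1C(=O)c1cc(Br)ccc1OC | intermediate
5 | isopropenylboronic acid pinacol ester | CC(=C)B1OC(C)(C)C(C)(C)O1 | starting material
6 | (R)-[2-methoxy-5-(prop-1-en-2-yl)phenyl][2-(methoxymethyl)pyrrolidin-1-yl]methanone | COC[C@H]1CCCN1C(=O)c1cc(C(C)=C)ccc1OC | intermediate
7 | B-(2-arylpropyl)-9-borabicyclo[3.3.1]nonane from 6 | COC[C@H]1CCCN1C(=O)c1cc(C(C)CB2C3CCCC2CCC3)ccc1OC | intermediate (not isolated)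
8 | (R)-[5-(1-hydroxypropan-2-yl)-2-methoxyphenyl][2-(methoxymethyl)pyrrolidin-1-yl]methanone, both epimers at C2 | COC[C@H]1CCCN1C(=O)c1cc(C(C)CO)ccc1OC | intermediate
9 | dipotassium amide enolate/alkoxide from Birch reduction of 8 | COC[C@H]1CCCN1C([O-])=C1C=C(C(C)C[O-])CC=C1OC.[K+].[K+] | intermediate (not isolated)
10 | Birch–methylation product: 1,4-cyclohexadiene, C11 (CH3, carboxamide), C10=C9 enol ether, C7=C6 with 1-hydroxypropan-2-yl arm | COC[C@H]3CCCN3C(=O)[C@@]1(C)C=C(C(C)CO)CC=C1OC | intermediate
11 | aldehyde of 10 (C1 = CHO), both epimers at C2 | COC[C@H]3CCCN3C(=O)[C@@]1(C)C=C(C(C)C=O)CC=C1OC | intermediate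
12 | (1E)-tert-butyldimethylsilyl dienol ether of 11 | COC[C@H]3CCCN3C(=O)[C@@]1(C)C=C(/C(C)=C/O[Si](C)(C)C(C)(C)C)CC=C1OC | intermediate
13 | methyl acrylate | C=CC(=O)OC | starting material
14 | Diels–Alder adduct: ring A′ with C1–OTBS and C4–CO2Me (mixture at C1/C4), C6–H trans to C11–CH3, ring B C10=C9 enol ether | COC[C@H]3CCCN3C(=O)[C@@]1(C)[C@@H]2CC(C(=O)OC)C(O[Si](C)(C)C(C)(C)C)C(C)=C2CC=C1OC | intermediate
15 | C10 ketone of the bicycle | COC[C@H]3CCCN3C(=O)[C@@]1(C)[C@@H]2CC(C(=O)OC)C(O[Si](C)(C)C(C)(C)C)C(C)=C2CCC1=O | intermediate
16 | C10 tertiary alcohol of the bicycle (C10–OH cis to C11–CH3) | COC[C@H]3CCCN3C(=O)[C@@]1(C)[C@@H]2CC(C(=O)OC)C(O[Si](C)(C)C(C)(C)C)C(C)=C2CC[C@]1(C)O | intermediate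
17 | tetrabutylammonium C1 alkoxide of the desilylated bicycle | COC[C@H]3CCCN3C(=O)[C@@]1(C)[C@@H]2CC(C(=O)OC)C([O-])C(C)=C2CC[C@]1(C)O.CCCC[N+](CCCC)(CCCC)CCCC | intermediate (not isolated)
18 | monocyclic (2Z)-enal methyl ester: C1 = CHO, C3 = CO2Me, C10–OH, C11 carboxamide | COC[C@H]3CCCN3C(=O)[C@@]1(C)[C@H](CCC(=O)OC)/C(=C(/C)C=O)CC[C@]1(C)O | intermediate
19 | triol (C1–OH, C3–OH, C10–OH), C11 carboxamide | COC[C@H]3CCCN3C(=O)[C@@]1(C)[C@H](CCCO)/C(=C(/C)CO)CC[C@]1(C)O | intermediate
20 | tris(triethylsilyl) ether of 19 | COC[C@H]3CCCN3C(=O)[C@@]1(C)[C@H](CCCO[Si](CC)(CC)CC)/C(=C(/C)CO[Si](CC)(CC)CC)CC[C@]1(C)O[Si](CC)(CC)CC | intermediate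
21 | C12 aldehyde | O=C[C@@]1(C)[C@H](CCCO[Si](CC)(CC)CC)/C(=C(/C)CO[Si](CC)(CC)CC)CC[C@]1(C)O[Si](CC)(CC)CC | intermediate
22 | C11-vinyl core | C=C[C@@]1(C)[C@H](CCCO[Si](CC)(CC)CC)/C(=C(/C)CO[Si](CC)(CC)CC)CC[C@]1(C)O[Si](CC)(CC)CC | intermediate
23 | 5-bromo-2-methylpent-2-ene | CC(C)=CCCBr | starting material
24 | 6-methylhept-5-en-1-yne | CC(C)=CCCC#C | intermediate
25 | (S)-benzyl glycidyl ether | O1C[C@H]1COCc2ccccc2 | starting material
26 | (E)-(2,6-dimethylhepta-1,5-dienyl)dimethylalane | CC(C)=CCC/C(C)=C/[Al](C)C | intermediate (not isolated)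
27 | (2S,4E)-1-(benzyloxy)-5,9-dimethyldeca-4,8-dien-2-ol | CC(C)=CCC/C(C)=C/C[C@H](O)COCc1ccccc1 | intermediate
28 | 1,3-syn C18–C19 epoxy alcohol | CC(C)=CCC[C@@]1(C)O[C@@H]1C[C@H](O)COCc2ccccc2 | intermediate
29 | C16 mesylate of 28 | CC(C)=CCC[C@@]1(C)O[C@@H]1C[C@H](OS(C)(=O)=O)COCc2ccccc2 | intermediate
30 | C18,C19-diol C16-mesylate | CC(C)=CCC[C@](C)(O)[C@H](O)C[C@H](OS(C)(=O)=O)COCc1ccccc1 | intermediate (not isolated)
31 | 5-(benzyloxymethyl)-2-methyl-2-(4-methylpent-3-enyl)oxolan-3-ol, C16/C18/C19 as in the target | CC(C)=CCC[C@]1(C)O[C@@H](COCc2ccccc2)C[C@H]1O | intermediate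
32 | 5-(hydroxymethyl)oxolan-3-ol analogue | CC(C)=CCC[C@]1(C)O[C@@H](CO)C[C@H]1O | intermediate
33 | oxolane-2-carbaldehyde (C15 = CHO) | CC(C)=CCC[C@]1(C)O[C@@H](C=O)C[C@H]1O | intermediate
34 | 5-ethynyl-2-methyl-2-(4-methylpent-3-enyl)oxolan-3-ol | CC(C)=CCC[C@]1(C)O[C@@H](C#C)C[C@H]1O | intermediate
35 | (E)-alkenyl(dimethyl)alane, C18–O as dimethylaluminium alkoxide | CC(C)=CCC[C@]1(C)O[C@@H](/C(C)=C/[Al](C)C)C[C@H]1O[Al](C)C | intermediate (not isolated)
36 | 5-[(E)-1-iodoprop-1-en-2-yl]-2-methyl-2-(4-methylpent-3-enyl)oxolan-3-ol | CC(C)=CCC[C@]1(C)O[C@@H](/C(C)=C/I)C[C@H]1O | intermediate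
37 | B-alkyl-9-BBN adduct of 22 (boron on C13) | B1(C2CCCC1CCC2)CC[C@@]3(C)[C@H](CCCO[Si](CC)(CC)CC)/C(=C(/C)CO[Si](CC)(CC)CC)CC[C@]3(C)O[Si](CC)(CC)CC | intermediate (not isolated)
38 | coupled C1,C3,C10-tris(triethylsilyl) ether | CC(C)=CCC[C@]1(C)O[C@@H](/C(C)=C/CC[C@@]2(C)[C@H](CCCO[Si](CC)(CC)CC)/C(=C(/C)CO[Si](CC)(CC)CC)CC[C@]2(C)O[Si](CC)(CC)CC)C[C@H]1O | intermediate
39 | tetraol (C1 allylic alcohol) | CC(C)=CCC[C@]1(C)O[C@@H](/C(C)=C/CC[C@@]2(C)[C@H](CCCO)/C(=C(/C)CO)CC[C@]2(C)O)C[C@H]1O | intermediate
40 | CNP0155390.1, (2Z,6R,10S,11S,14E,16R,18R,19S) | CC(C)=CCC[C@]1(C)O[C@@H](/C(C)=C/CC[C@@]2(C)[C@H](CCCO)/C(=C(/C)C=O)CC[C@]2(C)O)C[C@H]1O | target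

## Step count and least certain steps

Total: 26 steps. Longest linear sequence: 17 steps (steps 1–14 and 24–26, from 1); the oxolane fragment takes 9 steps (15–23).

**Step 7 (key step).** The cycloaddition may be slow because the reacting terminus C6 sits next to the quaternary C11. Thermal isomerisation or decomposition of the silyl dienol ether could then compete, and the alkyl substituents could erode the regiochemical and facial preference. The fallback makes the reaction intramolecular. It sets out from aldehyde 11: silylation of the dienol with diisopropylsilyl bis(triflate) and capping of the second Si–OTf with acrylic acid give the silicon-tethered triene F1. The tether forces C4 onto C1 and C5 onto C6, and the tethered Diels–Alder reaction should give the tricyclic silyl acetal F2 under milder conditions. Cleavage of both Si–O bonds (HF·pyridine) and esterification (trimethylsilyldiazomethane) give the hydroxy ester F3, whose O-silylation (TBSOTf) returns to the route at 14.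

**Step 10.** The alkoxide may fail to fragment, because an ester enolate is a poor leaving group, or the liberated enal may isomerise under basic fluoride. The fallback is a Grob fragmentation and sets out from 16. LiBH4 reduces the ester to the primary alcohol F4, which is tosylated to F5. Fluoride then triggers fragmentation across O–C1, C1–C4 and C3–OTs to the (Z)-enal bearing a C6 allyl group, F6. Luche reduction gives the allylic alcohol F7, and 9-BBN hydroboration–oxidation of the terminal olefin returns to the route at 19.

**Step 4.** With the unprotected hydroxyl as proton source, O-methylation, over-reduction or loss of facial selectivity may occur. The fallback sets out from 8: silylation (TBSCl) gives the silyl ether F8, the Birch reductive methylation is run with one equivalent of t-BuOH to give the diene F9, and TBAF returns to the route at 10.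

**Step 13.** The very hindered, α-quaternary amide may be reduced incompletely or over-reduced. The fallback sets out from 20: lithium amidotrihydroborate reduces the amide to the primary alcohol F10 (C12–OH), and Parikh–Doering oxidation returns to the route at 21.

**Step 17.** The directed epoxidation may be unselective or favour the 1,3-anti isomer, since the control rests on a conformational preference of the vanadate. The fallback sets out from 24: the alanate is opened with the (R)-enantiomer of 25 to give the C16-epimeric alcohol F11. Its anti epoxy alcohol F12 (C18/C19 as in 28) cyclises under acid (CSA) by direct attack of O16 on C19, with retention at C16 and inversion at C19, and returns to the route at 31.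

**Step 19.** Water opening of the trisubstituted epoxide may proceed with partial loss of configuration at C19 (carbocation character) or at C18. The fallback sets out from 28: Mitsunobu inversion at C16 (4-nitrobenzoic acid, PPh3, DIAD) gives the ester F13. Methanolysis gives the anti epoxy alcohol F12, which cyclises intramolecularly (CSA) and returns to the route at 31.

## Further compounds

F1 | step 7 | (acryloyloxy)diisopropylsilyl (1E)-dienol ether of 11 | COC[C@H]3CCCN3C(=O)[C@@]1(C)C=C(/C(C)=C/O[Si](C(C)C)(C(C)C)OC(=O)C=C)CC=C1OC
F2 | step 7 | tricyclic silicon-tethered Diels–Alder adduct (C1–O–Si–O–C3(=O)–C4 ring) | COC[C@H]3CCCN3C(=O)[C@@]1(C)[C@@H]2CC4C(O[Si](C(C)C)(C(C)C)OC4=O)C(C)=C2CC=C1OC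
F3 | step 7 | C1-hydroxy C4-methyl ester bicycle (desilyl 14) | COC[C@H]3CCCN3C(=O)[C@@]1(C)[C@@H]2CC(C(=O)OC)C(O)C(C)=C2CC=C1OC
F4 | step 10 | C3 primary alcohol of the bicycle | COC[C@H]3CCCN3C(=O)[C@@]1(C)[C@@H]2CC(CO)C(O[Si](C)(C)C(C)(C)C)C(C)=C2CC[C@]1(C)O
F5 | step 10 | C3 tosylate of the bicycle | COC[C@H]3CCCN3C(=O)[C@@]1(C)[C@@H]2CC(COS(=O)(=O)c4ccc(C)cc4)C(O[Si](C)(C)C(C)(C)C)C(C)=C2CC[C@]1(C)O
F6 | step 10 | (2Z)-enal with C6 allyl group | COC[C@H]3CCCN3C(=O)[C@@]1(C)[C@H](CC=C)/C(=C(/C)C=O)CC[C@]1(C)O
F7 | step 10 | allylic alcohol with C6 allyl group | COC[C@H]3CCCN3C(=O)[C@@]1(C)[C@H](CC=C)/C(=C(/C)CO)CC[C@]1(C)O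
F8 | step 4 | tert-butyldimethylsilyl ether of 8 | COC[C@H]1CCCN1C(=O)c1cc(C(C)CO[Si](C)(C)C(C)(C)C)ccc1OC
F9 | step 4 | tert-butyldimethylsilyl ether of 10 | COC[C@H]3CCCN3C(=O)[C@@]1(C)C=C(C(C)CO[Si](C)(C)C(C)(C)C)CC=C1OC
F10 | step 13 | C12 primary alcohol | OC[C@@]1(C)[C@H](CCCO[Si](CC)(CC)CC)/C(=C(/C)CO[Si](CC)(CC)CC)CC[C@]1(C)O[Si](CC)(CC)CC
F11 | step 17 | (2R,4E)-1-(benzyloxy)-5,9-dimethyldeca-4,8-dien-2-ol | CC(C)=CCC/C(C)=C/C[C@@H](O)COCc1ccccc1
F12 | step 17 | 1,3-anti C18–C19 epoxy alcohol (C16 epimer of 28) | CC(C)=CCC[C@@]1(C)O[C@@H]1C[C@@H](O)COCc2ccccc2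
F13 | step 19 | C16 4-nitrobenzoate with inverted C16 | CC(C)=CCC[C@@]1(C)O[C@@H]1C[C@@H](OC(=O)c2ccc(cc2)[N+](=O)[O-])COCc3ccccc3
A1 | alternative 1 | C7 cyclohexanone with C6, C10, C11 set | C=C[C@@]1(C)[C@H](CCCO[Si](C)(C)C(C)(C)C)C(=O)CC[C@]1(C)O[Si](CC)(CC)CC
A2 | alternative 1 | ethyl 2-(cyclohexylidene)propanoate, E/Z mixture at C2=C7 | C=C[C@@]1(C)[C@H](CCCO[Si](C)(C)C(C)(C)C)C(=C(C)C(=O)OCC)CC[C@]1(C)O[Si](CC)(CC)CC
A3 | alternative 2 | Robinson octalone (C3 ketone, C2=C7 in ring A) | C=C[C@@]1(C)[C@@H]2CCC(=O)C(C)=C2CC[C@]1(C)O
A4 | alternative 3 | cycloheptadiene ester from formal [4+3] (C1–C3 bonded, ring B ketal) | COC(=O)C1=CC[C@H]2CC3(CCC2=C(C)C1)OCCO3
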